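0.202 is the number to carry: the plateau share, the target standing at the end of a run per starting material consumed, averaged over the three earlier runs.

| setting | Monday's | Thursday's | Saturday's | flask |
|---|---|---|---|---|
| starting material | 0.19 M | 0.19 M | 0.19 M | 0.19 M |
| partner | 0.10 M | 0.16 M | 0.209 M | 0.209 M |
| free catalyst | 19 mM | 19 mM | 28 mM | 19 mM |
| added ligand | 20 mM | 20 mM | 20 mM | 20 mM |
| remark | run made earlier | run made earlier | run made earlier |  |
| time |  |  |  | 3.0 h |

| run | time / h | target / % | starting material / % |
|---|---|---|---|
| Monday's | 0.0333 | 13.2 | 81.1 |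
| Monday's | 0.0833 | 19.9 | 65.8 |
| Monday's | 0.200 | 15.5 | 52.0 |
| Monday's | 0.500 | 11.0 | 47.9 |
| Monday's | 1.33 | 11.1 | 47.2 |
| Monday's | 3.00 | 11.0 | 48.2 |
| Thursday's | 0.0333 | 16.6 | 74.4 |
| Thursday's | 0.0833 | 26.6 | 53.1 |
| Thursday's | 0.200 | 22.6 | 31.3 |
| Thursday's | 0.500 | 18.0 | 19.4 |
| Thursday's | 1.33 | 17.2 | 14.8 |
| Thursday's | 3.00 | 16.5 | 16.0 |
| Saturday's | 0.0333 | 27.5 | 60.8 |
| Saturday's | 0.100 | 36.6 | 27.0 |
| Saturday's | 0.333 | 21.3 | 4.2 |
| Saturday's | 1.00 | 20.0 | 1.6 |
| Saturday's | 3.00 | 19.7 | 0 |

(scatter of a reading: 0.5 percentage points)



- time up to 3.0 h at which target stands highest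
- the amount of target, in percent of the starting material charged, at that time

plateau share = target at the end / (charge − starting material left)
Monday 0.212, Thursday 0.196, Saturday 0.197

Partner comes first. Monday's run, at 0.526 equivalents, consumed 51.8 % of its starting material, and Thursday's, at 0.842, consumed 84.0 %, so one starting material goes per partner. The flask has 1.10 equivalents, which makes starting material the limiting reagent, and its end is reckoned at

target = 0.202 × 100 % = 20.2 %

Catalyst comes next. Saturday's run, with [free catalyst] = 28 mM, has a plateau share about the same as Thursday's. Its highest reading is 36.6 % at 0.100 h, against Thursday's 26.6 % at 0.0833 h, though Saturday also had more partner. The flask has Saturday's partner and Thursday's catalyst, so the reckoning here commits to a peak between those two readings. Added ligand and starting material stood at one charge in these runs and give no reading.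

The forecast gives 31 % (28 % to 34 %) at 0.1 h (0.07 h to 0.14 h), a point where this reckoning gives a bracket, extrapolating the peak readings “with diminishing gain”.

The flask gives 31.0 % at 0.104 h.

    partner + free catalyst ⇌ catalyst intermediate A (K = 2.30 M⁻¹, k = 13.0 M⁻¹ s⁻¹)
    starting material + catalyst intermediate A → catalyst intermediate B (k = 1.40 M⁻¹ s⁻¹)
    catalyst intermediate B → free catalyst + target (k = 0.0490 s⁻¹)
    target ⇌ isomer of the product (K = 3.90, k = 0.00390 s⁻¹)
    free catalyst + added ligand ⇌ idle complex (K = 57.0 M⁻¹, k = 43.0 M⁻¹ s⁻¹)

Target in the flask then falls to 20.4 % at 3.00 h, against the 20.2 % reckoned from the plateau share. The neighbour charged with 0.47 M of starting material has 0.445 equiv of partner, so partner becomes the limiting reagent there, and the same share gives 8.98 % target at the end. That neighbour ends with partner at 0 %, starting material at 55.5 % and target at 9.08 %.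

The numbers in the tables were computed with constants of no real substance; noise was put on by code.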